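**Retrosynthetic overview**

- The strategy rests on the one benzene ring, a 1,2,4,5-substituted hydroquinone: C1 carries the 3-(benzoyloxy)prop-1-en-2-yl group, C2 and C5 carry H, C3 carries OH, C4 carries CH3 and C6 carries the O-isobutyrate, so the para oxygens at C3 and C6 must stay different.
- Last disconnections: the C3–O benzyl ether (Lewis acid plus cation scavenger) and the C6–O isobutyrate, which lead back to a 4-benzyloxyphenol with only the C6 hydroxyl free.
- Key disconnection: ring bonds C2–C3, C1–C6 and C5–C6. A chromium benzyloxy(isopropenyl)carbene supplies C3 (already etherified), C4 with its methyl, and C5. A terminal enyne benzoate supplies C2, C1 and the finished side chain. One CO ligand supplies C6 with its free OH.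
- The carbene complex comes from 2-bromopropene, Cr(CO)6 and benzyl alcohol; the enyne comes from 2-bromoallyl alcohol and trimethylsilylacetylene by Sonogashira coupling, benzoylation and desilylation.
- Ring order: the benzannulation forms the only ring made in the route; the two phenyl rings are bought in.

Key step: step 6

Remark: the target has no stereocentre and no stereogenic double bond. In the SMILES strings the carbonyl ligands on chromium are written as Cr=C=O, and the η6-arene complex 13 is written as arene and Cr(CO)3 parts joined by a dot.

**Route**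

Step 1
Reactants: 1 2-bromopropene; 2 chromium hexacarbonyl
Product: 5 tetramethylammonium pentacarbonyl(2-methylprop-2-enoyl)chromate, via 2-propenyllithium 3 (not isolated), via lithium acylchromate 4 (not isolated)
Conditions: t-BuLi (2 equiv), Et2O, −78 °C; Cr(CO)6, Et2O, −78 °C to rt; then Me4NBr, H2O, rt
Reagents that add atoms: tetramethylammonium bromide, C[N+](C)(C)C.[Br-]
Why: Bromine–lithium exchange with two equivalents of tert-butyllithium (the second destroys the tert-butyl bromide) gives 2-propenyllithium, which adds to a CO ligand of Cr(CO)6 in the classical Fischer acylmetalate synthesis, and cation metathesis with Me4NBr should give the crystalline, storable acylate 5.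

Step 2
Reactants: 5 tetramethylammonium pentacarbonyl(2-methylprop-2-enoyl)chromate
Product: 7 pentacarbonyl[benzyloxy(prop-1-en-2-yl)carbene]chromium, via acetoxycarbene complex 6 (not isolated)
Conditions: AcBr, CH2Cl2, −40 °C; then BnOH, −40 to 0 °C
Reagents that add atoms: benzyl alcohol, OCc1ccccc1
Why: O-Acylation of the acylate gives acetoxycarbene 6, whose carbene carbon behaves like a mixed anhydride and undergoes addition–elimination with benzyl alcohol (the acyloxycarbene alcoholysis route to alkoxy Fischer carbenes other than methoxy), while the α-methyl group and the low temperature disfavour conjugate addition to the alkenyl carbene.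

Step 3
Reactants: 8 2-bromoallyl alcohol (2-bromoprop-2-en-1-ol); 9 trimethylsilylacetylene
Product: 10 2-methylene-4-(trimethylsilyl)but-3-yn-1-ol
Conditions: PdCl2(PPh3)2 (cat.), CuI (cat.), Et3N, THF, rt
Reagents that add atoms: none
Why: Sonogashira coupling, in which oxidative addition of the vinyl bromide to zerovalent palladium (formed in situ from PdCl2(PPh3)2), transmetalation from the copper acetylide of 9 and reductive elimination form the sp2–sp bond with the free primary alcohol tolerated.

Step 4
Reactants: 10 2-methylene-4-(trimethylsilyl)but-3-yn-1-ol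
Product: 11 2-methylene-4-(trimethylsilyl)but-3-yn-1-yl benzoate
Conditions: BzCl, Et3N, DMAP (cat.), CH2Cl2, 0 °C
Reagents that add atoms: benzoyl chloride, O=C(Cl)c1ccccc1
Why: DMAP-catalysed acylation of the unhindered primary allylic alcohol through the N-benzoylpyridinium ion, placed before desilylation so that the volatile free enynol is never handled.

Step 5
Reactants: 11 2-methylene-4-(trimethylsilyl)but-3-yn-1-yl benzoate
Product: 12 2-methylenebut-3-yn-1-yl benzoate
Conditions: Bu4NF, AcOH, THF, 0 °C
Reagents that add atoms: none
Why: Fluoride-induced protodesilylation of the alkynyl C–Si bond, with acetic acid buffering the fluoride so that the benzoate is not cleaved and the acetylide is protonated at once.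

Step 6
Reactants: 7 pentacarbonyl[benzyloxy(prop-1-en-2-yl)carbene]chromium; 12 2-methylenebut-3-yn-1-yl benzoate (1.5 equiv)
Product: 14 2-[5-(benzyloxy)-2-hydroxy-4-methylphenyl]prop-2-en-1-yl benzoate, via tricarbonylchromium arene complex 13 (not isolated)
Conditions: THF (about 0.3 M), 50 °C, Ar; then air, Et2O, rt, filtration through silica
Reagents that add atoms: none
Why: Thermal loss of one cis CO from 7 lets the terminal alkyne of 12 bind and insert into the Cr=C bond (C2–C3), CO then inserts to give an η4-vinylketene complex (C1–C6), a six-electron electrocyclisation closes C5–C6, and tautomerisation gives the phenol bound to Cr(CO)3 as 13, which air should free without oxidising the 4-alkoxyphenol to the quinone. The closest known reaction type is the Dötz benzannulation of alkenyl(alkoxy)carbene chromium complexes with terminal alkynes, conjugated enynes included. The one ring closed is the benzene ring, built as a formal [3+2+1] assembly whose ring-closing event is the electrocyclisation of the dienylketene; no stereocentre is formed. The step needs regioselective insertion that puts the substituted alkyne carbon next to the CO-derived C6 and the alkyne CH next to C3, and the large size difference between H and the substituted vinyl group of 12 secures this, because the substituent on the alkyne carbon that bonds to the carbene carbon clashes with a CO ligand in the η1,η3-vinylcarbene intermediate. It also needs phenol formation over cyclobutenone or five-membered-ring products, which chromium, an alkenyl carbene, THF and a moderate concentration favour. The alkene of 12 ends up on C1 cross-conjugated to the ketene and cannot join a six-membered closure, so the allyl benzoate should pass through unchanged, C3 arrives etherified and C6 arrives as the only free hydroxyl.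

Step 7
Reactants: 14 2-[5-(benzyloxy)-2-hydroxy-4-methylphenyl]prop-2-en-1-yl benzoate
Product: 15 2-[5-(benzyloxy)-4-methyl-2-(2-methylpropanoyloxy)phenyl]prop-2-en-1-yl benzoate
Conditions: i-PrCOCl, Et3N, DMAP (cat.), CH2Cl2, 0 °C
Reagents that add atoms: isobutyryl chloride (2-methylpropanoyl chloride), CC(C)C(=O)Cl
Why: DMAP-catalysed O-acylation of the only free hydroxyl of 14, run cold on freshly prepared material so that acylation outruns air oxidation and any closure of the phenoxide onto the allylic benzoate.

Step 8
Reactants: 15 2-[5-(benzyloxy)-4-methyl-2-(2-methylpropanoyloxy)phenyl]prop-2-en-1-yl benzoate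
Product: 16 2-[5-hydroxy-4-methyl-2-(2-methylpropanoyloxy)phenyl]prop-2-en-1-yl benzoate (CNP0245407.0)
Conditions: BCl3 (2 equiv), C6HMe5 (3 equiv), CH2Cl2, −78 °C; then H2O
Reagents that add atoms: none
Why: BCl3 coordinates the aryl benzyl ether oxygen and cleaves the O–benzyl bond at −78 °C while pentamethylbenzene, a non-Lewis-basic cation scavenger, traps the benzyl cation by Friedel–Crafts alkylation; both esters should survive at this temperature, and the alkene is shielded from protonation by the electron-withdrawing allylic benzoate and by the ortho acyloxy group that twists it out of conjugation.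

**Compound list**

1 | 2-bromopropene | C=C(C)Br | starting material
2 | chromium hexacarbonyl, Cr(CO)6 | [C-]#[O+].[C-]#[O+].[C-]#[O+].[C-]#[O+].[C-]#[O+].[C-]#[O+].[Cr] | starting material
3 | 2-propenyllithium | [Li]C(C)=C | intermediate
4 | lithium pentacarbonyl(2-methylprop-2-enoyl)chromate | [Li+].C=C(C)C([O-])=[Cr](=C=O)(=C=O)(=C=O)(=C=O)=C=O | intermediate
5 | tetramethylammonium pentacarbonyl(2-methylprop-2-enoyl)chromate | C[N+](C)(C)C.C=C(C)C([O-])=[Cr](=C=O)(=C=O)(=C=O)(=C=O)=C=O | intermediate
6 | pentacarbonyl[acetoxy(prop-1-en-2-yl)carbene]chromium | C=C(C)C(OC(C)=O)=[Cr](=C=O)(=C=O)(=C=O)(=C=O)=C=O | intermediate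
7 | pentacarbonyl[benzyloxy(prop-1-en-2-yl)carbene]chromium | C=C(C)C(OCc1ccccc1)=[Cr](=C=O)(=C=O)(=C=O)(=C=O)=C=O | intermediate
8 | 2-bromoallyl alcohol (2-bromoprop-2-en-1-ol) | OCC(Br)=C | starting material
9 | trimethylsilylacetylene | C#C[Si](C)(C)C | starting material
10 | 2-methylene-4-(trimethylsilyl)but-3-yn-1-ol | C=C(CO)C#C[Si](C)(C)C | intermediate
11 | 2-methylene-4-(trimethylsilyl)but-3-yn-1-yl benzoate | C=C(COC(=O)c1ccccc1)C#C[Si](C)(C)C | intermediate
12 | 2-methylenebut-3-yn-1-yl benzoate | C#CC(=C)COC(=O)c1ccccc1 | intermediate
13 | tricarbonyl(η6-arene)chromium complex of phenol 14 | C=C(COC(=O)c1ccccc1)c1cc(OCc2ccccc2)c(C)cc1O.O=C=[Cr](=C=O)=C=O | intermediate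
14 | 2-[5-(benzyloxy)-2-hydroxy-4-methylphenyl]prop-2-en-1-yl benzoate | C=C(COC(=O)c1ccccc1)c1cc(OCc2ccccc2)c(C)cc1O | intermediate
15 | 2-[5-(benzyloxy)-4-methyl-2-(2-methylpropanoyloxy)phenyl]prop-2-en-1-yl benzoate | C=C(COC(=O)c1ccccc1)c1cc(OCc2ccccc2)c(C)cc1OC(=O)C(C)C | intermediate
16 | 2-[5-hydroxy-4-methyl-2-(2-methylpropanoyloxy)phenyl]prop-2-en-1-yl benzoate (CNP0245407.0) | C=C(COC(=O)c1ccccc1)c1cc(O)c(C)cc1OC(=O)C(C)C | target

**Step count**

Total steps: 8. Longest linear sequence: 6 steps (steps 3, 4, 5, 6, 7 and 8, from 8 to 16); the carbene arm (steps 1 and 2) joins at step 6.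

**Steps most likely to fail, with fallbacks**

Step 6. What may go wrong: the chromium vinylketene may divert to non-aromatic products, or the allylic benzoate may be lost in the warm, reducing chromium medium. That loss could occur by ionisation at zerovalent chromium or by closure of the new ortho phenol onto the allylic carbon to give a benzofuran. The fallback keeps the annulation but carries no allylic oxygen through it and oxidises afterwards. It sets out from 7, which is heated in THF at 50 °C with commercial 2-methylbut-1-en-3-yne and then aired. This should give, through the tricarbonylchromium complex of the new phenol F1, 4-(benzyloxy)-5-methyl-2-(prop-1-en-2-yl)phenol F2. Acylation with isobutyryl chloride, Et3N and catalytic DMAP gives 4-(benzyloxy)-5-methyl-2-(prop-1-en-2-yl)phenyl 2-methylpropanoate F3. Allylic hydroxylation of its only allylic methyl group with catalytic SeO2 and t-BuOOH in CH2Cl2 (ene reaction, then [2,3]-shift) gives 4-(benzyloxy)-2-(3-hydroxyprop-1-en-2-yl)-5-methylphenyl 2-methylpropanoate F4. Benzoylation with BzCl and pyridine at 0 °C brings the route back at 15.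

Step 8. What may go wrong: Lewis-acid damage before the benzyl ether is gone, by protonation or chloride addition at the 1,1-disubstituted alkene, ionisation of the allylic benzoate, or loss of the aryl isobutyrate. The fallback replaces the benzyl ether by a 4-methoxybenzyl ether that is removed oxidatively. It sets out from 5, which is treated with AcBr and then 4-methoxybenzyl alcohol (through 6) to give pentacarbonyl[(4-methoxybenzyloxy)(prop-1-en-2-yl)carbene]chromium F5. Benzannulation of F5 with 12 under the conditions of step 6 gives, through the tricarbonylchromium arene complex F6, 2-[2-hydroxy-5-(4-methoxybenzyloxy)-4-methylphenyl]prop-2-en-1-yl benzoate F7. Isobutyrylation as in step 7 gives 2-[5-(4-methoxybenzyloxy)-4-methyl-2-(2-methylpropanoyloxy)phenyl]prop-2-en-1-yl benzoate F8. DDQ in CH2Cl2 with pH 7 buffer at 0 °C then cleaves the 4-methoxybenzyl ether by hydride abstraction and hydrolysis, and the route comes back at 16.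

Step 2. What may go wrong: thermal decomposition of the acetoxycarbene before alcoholysis, or conjugate addition of benzyl alcohol to the electrophilic alkenyl carbene. The fallback forms the O–CH2 bond by alkylation of the acylate oxygen instead of substitution at the carbene carbon. It sets out from 5. Benzyl trifluoromethanesulfonate F9 is made at −78 °C in CH2Cl2 from benzyl alcohol, Tf2O and 2,6-di-tert-butyl-4-methylpyridine, and is added cold to 5 (−78 to −20 °C). Hard O-alkylation of the acylmetalate by an alkyl triflate should give the benzyloxy carbene directly, and the route comes back at 7.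

**Further compounds**

F1 | step 6 | tricarbonyl(η6-arene)chromium complex of phenol F2 | C=C(C)c1cc(OCc2ccccc2)c(C)cc1O.O=C=[Cr](=C=O)=C=O
F2 | step 6 | 4-(benzyloxy)-5-methyl-2-(prop-1-en-2-yl)phenol | C=C(C)c1cc(OCc2ccccc2)c(C)cc1O
F3 | step 6 | 4-(benzyloxy)-5-methyl-2-(prop-1-en-2-yl)phenyl 2-methylpropanoate | C=C(C)c1cc(OCc2ccccc2)c(C)cc1OC(=O)C(C)C
F4 | step 6 | 4-(benzyloxy)-2-(3-hydroxyprop-1-en-2-yl)-5-methylphenyl 2-methylpropanoate | C=C(CO)c1cc(OCc2ccccc2)c(C)cc1OC(=O)C(C)C
F5 | step 8 | pentacarbonyl[(4-methoxybenzyloxy)(prop-1-en-2-yl)carbene]chromium | C=C(C)C(OCc1ccc(OC)cc1)=[Cr](=C=O)(=C=O)(=C=O)(=C=O)=C=O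
F6 | step 8 | tricarbonyl(η6-arene)chromium complex of phenol F7 | C=C(COC(=O)c1ccccc1)c1cc(OCc2ccc(OC)cc2)c(C)cc1O.O=C=[Cr](=C=O)=C=O
F7 | step 8 | 2-[2-hydroxy-5-(4-methoxybenzyloxy)-4-methylphenyl]prop-2-en-1-yl benzoate | C=C(COC(=O)c1ccccc1)c1cc(OCc2ccc(OC)cc2)c(C)cc1O
F8 | step 8 | 2-[5-(4-methoxybenzyloxy)-4-methyl-2-(2-methylpropanoyloxy)phenyl]prop-2-en-1-yl benzoate | C=C(COC(=O)c1ccccc1)c1cc(OCc2ccc(OC)cc2)c(C)cc1OC(=O)C(C)C
F9 | step 2 | benzyl trifluoromethanesulfonate | O=S(=O)(OCc1ccccc1)C(F)(F)F
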